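A leftover of this chemistry is isomer of the product, so the sum to do is what share of the substrate escapes it as target.

    substrate ⇌ other conformer (K1 = 0.44, k1 = 15 min⁻¹)
    substrate + catalyst → catalyst + target (k2 = 130 M⁻¹ min⁻¹)
    catalyst + other conformer → catalyst + isomer of the product (k3 = 630 M⁻¹ min⁻¹)
    2 substrate → homo dimer (k4 = 0.95 M⁻¹ min⁻¹)

| setting | Wednesday's | Sunday's | Thursday's | Monday's |
|---|---|---|---|---|
| substrate | 0.050 M (fed, over 9.60 min) | 0.050 M | 0.050 M | 0.050 M |
| catalyst | 5 mol% | 5 mol% | 5 mol% | 5 mol% |
| time | 12 min |  | 12 min | 12 min |
| remark | a stirred flask in which substrate is dosed at a steady rate over 9.60 min without added volume, worked up at 12 min | a single well-mixed tank run continuously and read at steady state, 12 min in it on average | a closed flask charged with all of it at once and left for 12 min | plug flow through a tube for 12 min, no back-mixing |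

- a species is counted by the substrate in it: one homo dimer counts as two
- a step written with two of one species runs at k times the square of its concentration and takes two of it each time
- the stated concentrations are those of everything mixed, before any reaction; amounts are the same in each set-up
- the feed brings no volume worth counting
- run time (Wednesday's): 12 min

* the set-up with the highest amount of target at the outlet or at the end, in percent of the substrate put in ("none" if the first two lie within 2 percentage points) (Wednesday's / Sunday's / Thursday's / Monday's / none)
* amount of target at the outlet or at the end, in percent of the substrate put in, Wednesday's
* amount of target at the outlet or at the end, in percent of the substrate put in, Sunday's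
* amount of target at the outlet or at the end, in percent of the substrate put in, Thursday's
* amount of target at the outlet or at the end, in percent of the substrate put in, Monday's

The bench rule is Curtin–Hammett control: conformers that interconvert faster than they react count as one pool, and the product ratio follows from the equilibrium constant and the two catalysed rate constants. It seems to apply, because substrate has a half-life of 2.8 s by the forward conformer change alone and, as charged in Thursday's flask, one of 2.1 min by the catalysed step to target alone. Catalyst comes back after each turn, so c(catalyst) stays at 0.00250 M. The rule sets 130 M⁻¹ min⁻¹ against 277 M⁻¹ min⁻¹ and gives target 31.9%.

The border lies in one ratio. Other conformer returns to substrate at 34.1 min⁻¹ and drains to isomer of the product at 1.58 min⁻¹, and the drain over the return is 0.0462. So c(other conformer)/c(substrate), taken over the whole run, lags at 0.421, lower than the equilibrium constant. That lifts the figure to 32.9%: this is the target share, the fraction of the catalysed turnover that gives target.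

The pool then falls exponentially, with rate constant 0.695 min⁻¹. By that decay, about 0.0239% of it remains at the end in Thursday's flask. Integrating the squared substrate concentration over that decay puts the share of Thursday's charge lost to homo dimer at about 3.39%. My reckoning for Thursday's flask is therefore 31.8%, and Monday's tube, where each slice behaves as a closed flask, gets the same. By the same decay, Wednesday's flask still holds about 2.83% of its charge as pool at the end, which gives 32.0% before its homo dimer is taken off. My call is none.

The forecast gave 31.7% for Wednesday's, 29.2% for Sunday's, 31.8% for Thursday's and 31.8% for Monday's, called none, and reasoned: "The conformers equilibrate far faster than anything else happens".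

The simulation gives 31.7%, 29.2%, 31.8% and 31.8% in that order, and the call is none. With the step to homo dimer struck out, Thursday's flask reads 32.9%, beside the target share of 32.9%. Sunday's tank stands at the outlet with 7.50% substrate and 3.15% other conformer, so 89.4% of the charge has left the pool, homo dimer included. The target share of that figure is 29.4%, and the tank reads 29.2%.

Its constants are assumed; no experiment stands behind them.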